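**Retrosynthetic overview** (indane numbering: C1 carries the carbinol carbon Cα, C2 the 3,5-dihydroxyphenyl ring, C3 the 4-hydroxyphenyl ring; C3a–C7a is the resorcinol ring with O at C4 and C6)
1. Target ⇒ global O-deprotection: five benzyl ethers (hydrogenolysis) and one aryl triflate on the carbinol-side ring (hydroxide).
2. The five-membered ring, the only ring formed, is opened at C3–C3a: Friedel–Crafts closure of a C3 benzylic cation (from protonation of a C2=C3 stilbene) onto the ring carbon ortho/para to the two ether oxygens.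
3. Key disconnection C1–Cα: allylboration of 4-(triflyloxy)benzaldehyde by a 1,2,3-triaryl allylboron reagent carrying boron on the future C3.
4. Enabling feature: C1–C2–C3 is an allyl triad. C3 is benzylic to the para-oxygenated ring (it can hold boron, later a cation), and C1 is the γ-terminus next to the resorcinol ring, so C1 attacks the aldehyde while the double bond moves to C2=C3, placed for ring closure.
5. The allylboronate comes from a 1,2-metallate rearrangement of a lithiated 4-(benzyloxy)benzyl carbamate with a geometry-defined 1,2-diarylvinyl boronate; the C–B centre is relayed to C1/Cα (chair transition state), then to C2/C3 (ring closure).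

Key step: step 6

Assumption: in step 5 the antipode of the chiral bis(oxazoline) ligand is used that makes the (R)-configured lithiated carbamate the dominant, reacting complex (dynamic thermodynamic resolution of configurationally labile lithiated O-benzyl carbamates); borylation by the boronic ester is taken to occur with retention and the 1,2-shift with inversion.

**Step 1**
Reactants: 1 3,5-bis(benzyloxy)benzaldehyde
Product: 2 1,3-bis(benzyloxy)-5-ethynylbenzene
Conditions: dimethyl (1-diazo-2-oxopropyl)phosphonate, K2CO3, MeOH/THF, rt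
Reagents that add atoms: dimethyl (1-diazo-2-oxopropyl)phosphonate CC(=O)C(=[N+]=[N-])P(=O)(OC)OC
Why: Seyferth–Gilbert homologation with the Ohira–Bestmann reagent should turn the aryl aldehyde into the terminal alkyne under mild carbonate conditions that leave the benzyl ethers untouched.

**Step 2**
Reactants: 2 1,3-bis(benzyloxy)-5-ethynylbenzene
Product: 5 2-{[3,5-bis(benzyloxy)phenyl]ethynyl}-4,4,5,5-tetramethyl-1,3,2-dioxaborolane, via lithium acetylide 3 (not isolated), via lithium alkynyl(isopropoxy)borate 4 (not isolated)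
Conditions: n-BuLi, THF, −78 °C; 2-isopropoxy-4,4,5,5-tetramethyl-1,3,2-dioxaborolane, −78 °C; anhydrous HCl/Et2O, −78 °C → rt
Reagents that add atoms: 2-isopropoxy-4,4,5,5-tetramethyl-1,3,2-dioxaborolane CC(C)OB1OC(C)(C)C(C)(C)O1
Why: Deprotonation of the terminal alkyne, borylation with an alkoxyboronate and anhydrous acid release of the borate is the standard preparation of 1-alkynyl pinacol boronates.

**Step 3**
Reactants: 5 2-{[3,5-bis(benzyloxy)phenyl]ethynyl}-4,4,5,5-tetramethyl-1,3,2-dioxaborolane; 6 1,3-bis(benzyloxy)-5-bromobenzene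
Product: 8 (E)-2-{1,2-bis[3,5-bis(benzyloxy)phenyl]ethenyl}-4,4,5,5-tetramethyl-1,3,2-dioxaborolane, via gem-borazirconocene alkene 7 (not isolated)
Conditions: Cp2Zr(H)Cl, THF, rt; then 6, Pd(PPh3)4 (5 mol %), ZnCl2 (20 mol %), THF, 50 °C
Reagents that add atoms: none
Why: syn-Hydrozirconation of a 1-alkynyl boronate places zirconium on the boron-bearing carbon cis to the new vinylic hydrogen, and Negishi-type palladium coupling of the C–Zr bond with retention should then fix the two aryl groups trans and boron cis to the β-aryl group.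

**Step 4**
Reactants: 9 [4-(benzyloxy)phenyl]methanol; 10 N,N-diisopropylcarbamoyl chloride
Product: 11 4-(benzyloxy)benzyl N,N-diisopropylcarbamate
Conditions: Et3N, DMAP (cat.), CH2Cl2, reflux
Reagents that add atoms: none
Why: O-Carbamoylation of a primary benzylic alcohol installs the directing and leaving group needed for lithiation–borylation.

**Step 5**
Reactants: 11 4-(benzyloxy)benzyl N,N-diisopropylcarbamate; 8 (E)-2-{1,2-bis[3,5-bis(benzyloxy)phenyl]ethenyl}-4,4,5,5-tetramethyl-1,3,2-dioxaborolane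
Product: 14 2-{(1S,2E)-1-[4-(benzyloxy)phenyl]-2,3-bis[3,5-bis(benzyloxy)phenyl]prop-2-en-1-yl}-4,4,5,5-tetramethyl-1,3,2-dioxaborolane, via lithiated carbamate 12 (not isolated), via boronate complex 13 (not isolated)
Conditions: s-BuLi, chiral bis(oxazoline) ligand, toluene, −78 °C (equilibration); 8, −78 °C; MgBr2·OEt2/MeOH, −78 °C → rt
Reagents that add atoms: none
Why: Lithiation–borylation: carbamate-directed benzylic lithiation under the chiral ligand gives the (R)-carbenoid, which is borylated with retention and then undergoes a stereoinvertive 1,2-metallate rearrangement (alkenyl migration, loss of carbamate) that should set the S-configured C–B centre while the alkene geometry is carried over unchanged.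

**Step 6**
Reactants: 14 2-{(1S,2E)-1-[4-(benzyloxy)phenyl]-2,3-bis[3,5-bis(benzyloxy)phenyl]prop-2-en-1-yl}-4,4,5,5-tetramethyl-1,3,2-dioxaborolane; 15 4-formylphenyl trifluoromethanesulfonate
Product: 18 (1R,2S,3Z)-4-[4-(benzyloxy)phenyl]-2,3-bis[3,5-bis(benzyloxy)phenyl]-1-{4-[(trifluoromethylsulfonyl)oxy]phenyl}but-3-en-1-ol, via allyl(butyl)borinic ester 16 (not isolated), via O-borinate adduct 17 (not isolated)
Conditions: n-BuLi, THF, −78 °C; (CF3CO)2O, −78 °C; then 15, −78 °C → rt; aq. NaHCO3 work-up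
Reagents that add atoms: none
Why: n-BuLi/TFAA converts the pinacol boronate into the more Lewis-acidic allyl(butyl)borinic ester, which adds to the aldehyde through a closed six-membered chair transition state with allylic transposition (SE2′), forming the C1–Cα bond while the double bond moves to C2=C3. The closest known reaction is the allylboration of aldehydes with α-substituted allyl and crotyl pinacol boronates via borinic esters generated in situ. No ring is closed in this step. The syn relation of the two new stereocentres (C1 and Cα) follows from the γ-aryl group being cis to the boron-bearing carbon (Z-crotyl-type geometry, aldehyde aryl equatorial); their absolute sense comes from the C–B stereocentre, whose aryl group should take the pseudo-equatorial position to avoid 1,3-allylic strain with the cis γ-aryl group, a preference the borinic ester is known to reinforce. The step needs γ- over α-attack, secured by the cyclic boron-delivered mechanism with boron fixed on the carbon next to the para-alkoxyphenyl ring, and one chair over its α-axial alternative. The triflate makes the aldehyde a strong electrophile and will later keep the carbinol from ionising.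

**Step 7**
Reactants: 18 (1R,2S,3Z)-4-[4-(benzyloxy)phenyl]-2,3-bis[3,5-bis(benzyloxy)phenyl]-1-{4-[(trifluoromethylsulfonyl)oxy]phenyl}but-3-en-1-ol
Product: 19 4-{(R)-[(1R,2S,3R)-4,6-bis(benzyloxy)-3-[4-(benzyloxy)phenyl]-2-[3,5-bis(benzyloxy)phenyl]-2,3-dihydro-1H-inden-1-yl](hydroxy)methyl}phenyl trifluoromethanesulfonate
Conditions: CF3CO2H (5 equiv), CH2Cl2 (0.01 M), −20 → 0 °C; aq. NaHCO3/MeOH work-up
Reagents that add atoms: none
Why: Protonation of the electron-rich stilbene at C2 gives the 4-benzyloxybenzyl cation at C3, which is captured in an intramolecular Friedel–Crafts alkylation by the neighbouring 3,5-bis(benzyloxy)phenyl ring at its carbon ortho/para to the two ether oxygens (five-membered ring closure), the reversible protonation and O-trapping steps being expected to funnel the bias of the C1 stereocentre into the all-trans arrangement at C2 and C3, while the triflate-bearing ring keeps the free carbinol from ionising.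

**Step 8**
Reactants: 19 4-{(R)-[(1R,2S,3R)-4,6-bis(benzyloxy)-3-[4-(benzyloxy)phenyl]-2-[3,5-bis(benzyloxy)phenyl]-2,3-dihydro-1H-inden-1-yl](hydroxy)methyl}phenyl trifluoromethanesulfonate
Product: 20 4-{(R)-[(1R,2S,3R)-2-(3,5-dihydroxyphenyl)-4,6-dihydroxy-3-(4-hydroxyphenyl)-2,3-dihydro-1H-inden-1-yl](hydroxy)methyl}phenyl trifluoromethanesulfonate
Conditions: H2 (1 atm), 10% Pd/C, EtOAc/MeOH, rt
Reagents that add atoms: none
Why: Neutral hydrogenolysis should remove the five aryl benzyl ethers, while the benzylic C–O bond of the carbinol is spared because its aryl ring is electron-poor as the triflate and no stereocentre is touched.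

**Step 9**
Reactants: 20 4-{(R)-[(1R,2S,3R)-2-(3,5-dihydroxyphenyl)-4,6-dihydroxy-3-(4-hydroxyphenyl)-2,3-dihydro-1H-inden-1-yl](hydroxy)methyl}phenyl trifluoromethanesulfonate
Product: 21 (1R,2S,3R)-2-(3,5-dihydroxyphenyl)-1-[(R)-hydroxy(4-hydroxyphenyl)methyl]-3-(4-hydroxyphenyl)-2,3-dihydro-1H-indene-4,6-diol (target)
Conditions: Et4NOH (aq.), 1,4-dioxane, rt, argon; then aq. NH4Cl
Reagents that add atoms: none
Why: Hydroxide attacks sulfur of the aryl triflate (S–O cleavage) under mild basic conditions that should not ionise the benzylic alcohol or disturb any stereocentre.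

**Compound list**
1 | 3,5-bis(benzyloxy)benzaldehyde | O=Cc1cc(OCc2ccccc2)cc(OCc2ccccc2)c1 | starting material
2 | 1,3-bis(benzyloxy)-5-ethynylbenzene | C#Cc1cc(OCc2ccccc2)cc(OCc2ccccc2)c1 | intermediate
3 | lithium [3,5-bis(benzyloxy)phenyl]acetylide | [Li]C#Cc1cc(OCc2ccccc2)cc(OCc2ccccc2)c1 | intermediate
4 | lithium {[3,5-bis(benzyloxy)phenyl]ethynyl}(isopropoxy)(pinacolato)borate | [Li+].CC(C)O[B-]1(OC(C)(C)C(C)(C)O1)C#Cc1cc(OCc2ccccc2)cc(OCc2ccccc2)c1 | intermediate
5 | 2-{[3,5-bis(benzyloxy)phenyl]ethynyl}-4,4,5,5-tetramethyl-1,3,2-dioxaborolane | CC1(C)OB(OC1(C)C)C#Cc1cc(OCc2ccccc2)cc(OCc2ccccc2)c1 | intermediate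
6 | 1,3-bis(benzyloxy)-5-bromobenzene | Brc1cc(OCc2ccccc2)cc(OCc2ccccc2)c1 | starting material
7 | chlorobis(cyclopentadienyl){2-[3,5-bis(benzyloxy)phenyl]-1-(pinacolboryl)ethenyl}zirconium, Zr cis to the vinylic H | Cl[Zr](C1C=CC=C1)(C1C=CC=C1)/C(B1OC(C)(C)C(C)(C)O1)=C/c1cc(OCc2ccccc2)cc(OCc2ccccc2)c1 | intermediate
8 | (E)-2-{1,2-bis[3,5-bis(benzyloxy)phenyl]ethenyl}-4,4,5,5-tetramethyl-1,3,2-dioxaborolane (aryl groups trans, boron cis to the β-aryl group) | CC1(C)OB(OC1(C)C)/C(=C\c1cc(OCc2ccccc2)cc(OCc2ccccc2)c1)c1cc(OCc2ccccc2)cc(OCc2ccccc2)c1 | intermediate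
9 | [4-(benzyloxy)phenyl]methanol | OCc1ccc(OCc2ccccc2)cc1 | starting material
10 | N,N-diisopropylcarbamoyl chloride | CC(C)N(C(C)C)C(Cl)=O | starting material
11 | 4-(benzyloxy)benzyl N,N-diisopropylcarbamate | CC(C)N(C(C)C)C(=O)OCc1ccc(OCc2ccccc2)cc1 | intermediate
12 | (R)-α-lithio-4-(benzyloxy)benzyl N,N-diisopropylcarbamate (ligand complex) | c1ccccc1COc1ccc(cc1)[C@@H]([Li])OC(=O)N(C(C)C)C(C)C | intermediate
13 | lithium boronate complex of 12 and 8 (R at the carbamate-bearing carbon) | [Li+].c1ccccc1COc1ccc(cc1)[C@@H]([B-]2(OC(C)(C)C(C)(C)O2)/C(=C\c1cc(OCc3ccccc3)cc(OCc3ccccc3)c1)c1cc(OCc3ccccc3)cc(OCc3ccccc3)c1)OC(=O)N(C(C)C)C(C)C | intermediate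
14 | 2-{(1S,2E)-1-[4-(benzyloxy)phenyl]-2,3-bis[3,5-bis(benzyloxy)phenyl]prop-2-en-1-yl}-4,4,5,5-tetramethyl-1,3,2-dioxaborolane | c1ccccc1COc1ccc(cc1)[C@H](B1OC(C)(C)C(C)(C)O1)/C(=C\c1cc(OCc2ccccc2)cc(OCc2ccccc2)c1)c1cc(OCc2ccccc2)cc(OCc2ccccc2)c1 | intermediate
15 | 4-formylphenyl trifluoromethanesulfonate | O=Cc1ccc(OS(=O)(=O)C(F)(F)F)cc1 | starting material
16 | butyl[(1S,2E)-triarylallyl]borinic ester of pinacol mono(trifluoroacetate), derived from 14 | c1ccccc1COc1ccc(cc1)[C@H](B(CCCC)OC(C)(C)C(C)(C)OC(=O)C(F)(F)F)/C(=C\c1cc(OCc2ccccc2)cc(OCc2ccccc2)c1)c1cc(OCc2ccccc2)cc(OCc2ccccc2)c1 | intermediate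
17 | O-butylborinate of alcohol 18 | c1ccccc1COc1cc(OCc2ccccc2)cc(c1)[C@H]([C@@H](OB(CCCC)OC(C)(C)C(C)(C)OC(=O)C(F)(F)F)c1ccc(OS(=O)(=O)C(F)(F)F)cc1)/C(=C/c1ccc(OCc2ccccc2)cc1)c1cc(OCc2ccccc2)cc(OCc2ccccc2)c1 | intermediate
18 | (1R,2S,3Z)-4-[4-(benzyloxy)phenyl]-2,3-bis[3,5-bis(benzyloxy)phenyl]-1-{4-[(trifluoromethylsulfonyl)oxy]phenyl}but-3-en-1-ol | c1ccccc1COc1cc(OCc2ccccc2)cc(c1)[C@H]([C@@H](O)c1ccc(OS(=O)(=O)C(F)(F)F)cc1)/C(=C/c1ccc(OCc2ccccc2)cc1)c1cc(OCc2ccccc2)cc(OCc2ccccc2)c1 | intermediate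
19 | 4-{(R)-[(1R,2S,3R)-4,6-bis(benzyloxy)-3-[4-(benzyloxy)phenyl]-2-[3,5-bis(benzyloxy)phenyl]-2,3-dihydro-1H-inden-1-yl](hydroxy)methyl}phenyl trifluoromethanesulfonate | c1ccccc1COc1ccc([C@@H]2c3c(OCc4ccccc4)cc(OCc4ccccc4)cc3[C@H]([C@@H](O)c3ccc(OS(=O)(=O)C(F)(F)F)cc3)[C@H]2c2cc(OCc3ccccc3)cc(OCc3ccccc3)c2)cc1 | intermediate
20 | 4-{(R)-[(1R,2S,3R)-2-(3,5-dihydroxyphenyl)-4,6-dihydroxy-3-(4-hydroxyphenyl)-2,3-dihydro-1H-inden-1-yl](hydroxy)methyl}phenyl trifluoromethanesulfonate | Oc1ccc([C@@H]2c3c(O)cc(O)cc3[C@H]([C@@H](O)c3ccc(OS(=O)(=O)C(F)(F)F)cc3)[C@H]2c2cc(O)cc(O)c2)cc1 | intermediate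
21 | (1R,2S,3R)-2-(3,5-dihydroxyphenyl)-1-[(R)-hydroxy(4-hydroxyphenyl)methyl]-3-(4-hydroxyphenyl)-2,3-dihydro-1H-indene-4,6-diol | Oc1ccc([C@@H]2c3c(O)cc(O)cc3[C@H]([C@@H](O)c3ccc(O)cc3)[C@H]2c2cc(O)cc(O)c2)cc1 | target

**Totals**
Total step count: 9. Longest linear sequence: 8 steps (1 → 21 through steps 1, 2, 3, 5, 6, 7, 8, 9).

**Steps most likely to fail**

Step 6. The two chair transition states (α-aryl pseudo-equatorial against pseudo-axial) may compete, because 1,2-allylic strain with the aryl group on the central carbon opposes the 1,3-allylic strain that favours the desired one; this would lower the enantiomeric purity, and the congested reagent may also add slowly. Fallback: the stereocentre on boron is removed from the problem and the sense is set by a chiral acid. Setting out from 8, Matteson homologation (BrCH2Cl, n-BuLi, THF, −78 °C → rt) would give 2-{(2E)-2,3-bis[3,5-bis(benzyloxy)phenyl]prop-2-en-1-yl}-4,4,5,5-tetramethyl-1,3,2-dioxaborolane F3. Chiral phosphoric acid–catalysed allylboration of 15 with F3 ((R)-TRIP, toluene, −30 °C) should give the syn alcohol (1R,2S)-2,3-bis[3,5-bis(benzyloxy)phenyl]-1-{4-[(trifluoromethylsulfonyl)oxy]phenyl}but-3-en-1-ol F4. A Heck arylation of its 1,1-disubstituted alkene with 1-(benzyloxy)-4-iodobenzene (Pd(OAc)2, P(o-tol)3, Et3N, MeCN, 80 °C) then comes back to the route at 18, possibly mixed with its (3E)-alkene isomer F5, which feeds the same cation in step 7.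

Step 5. The configuration at the lithiated benzylic carbon may erode (epimerisation of the carbenoid, or reversible or ionising behaviour of the boronate complex of an electron-rich benzylic carbamate), and the hindered alkenyl boronate may be captured incompletely. Fallback: asymmetric lithiation is given up. Setting out from 11 and 8, lithiation with s-BuLi/TMEDA (Et2O, −78 °C) and the same borylation/1,2-shift would give the racemic 2-{(2E)-1-[4-(benzyloxy)phenyl]-2,3-bis[3,5-bis(benzyloxy)phenyl]prop-2-en-1-yl}-4,4,5,5-tetramethyl-1,3,2-dioxaborolane F1. The conditions of step 6 would convert it into the racemic syn alcohol, that is 18 together with its mirror image, the (1S,2R,3Z)-alcohol F2. Preparative chromatography on a chiral stationary phase removes F2 and comes back to the route at 18.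

Step 7. Facial control in the protonation and ring closure may be poor, the free hydroxyl may divert the C3 cation into a tetrahydrofuran, and acid may fragment the homoallylic alcohol. Fallback: the hydroxyl is masked before cyclisation. Setting out from 18, silylation (TBSOTf, 2,6-lutidine, CH2Cl2, 0 °C) would give the tert-butyldimethylsilyl ether of 18 F6. Lewis-acid cyclisation (BF3·OEt2, CH2Cl2, −40 °C), in which oxygen can no longer trap the cation and the bulkier C1 substituent sharpens the anti preference at C2, should give the tert-butyldimethylsilyl ether of 19 F7. Desilylation with HF·pyridine (THF, 0 °C) comes back to the route at 19.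

**Further compounds**
F1 | step 5 | racemic 2-{(2E)-1-[4-(benzyloxy)phenyl]-2,3-bis[3,5-bis(benzyloxy)phenyl]prop-2-en-1-yl}-4,4,5,5-tetramethyl-1,3,2-dioxaborolane | c1ccccc1COc1ccc(cc1)C(B1OC(C)(C)C(C)(C)O1)/C(=C\c1cc(OCc2ccccc2)cc(OCc2ccccc2)c1)c1cc(OCc2ccccc2)cc(OCc2ccccc2)c1
F2 | step 5 | (1S,2R,3Z)-4-[4-(benzyloxy)phenyl]-2,3-bis[3,5-bis(benzyloxy)phenyl]-1-{4-[(trifluoromethylsulfonyl)oxy]phenyl}but-3-en-1-ol (mirror image of 18) | c1ccccc1COc1cc(OCc2ccccc2)cc(c1)[C@@H]([C@H](O)c1ccc(OS(=O)(=O)C(F)(F)F)cc1)/C(=C/c1ccc(OCc2ccccc2)cc1)c1cc(OCc2ccccc2)cc(OCc2ccccc2)c1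
F3 | step 6 | 2-{(2E)-2,3-bis[3,5-bis(benzyloxy)phenyl]prop-2-en-1-yl}-4,4,5,5-tetramethyl-1,3,2-dioxaborolane | CC1(C)OB(C/C(=C\c2cc(OCc3ccccc3)cc(OCc3ccccc3)c2)c2cc(OCc3ccccc3)cc(OCc3ccccc3)c2)OC1(C)C
F4 | step 6 | (1R,2S)-2,3-bis[3,5-bis(benzyloxy)phenyl]-1-{4-[(trifluoromethylsulfonyl)oxy]phenyl}but-3-en-1-ol | c1ccccc1COc1cc(OCc2ccccc2)cc(c1)[C@H]([C@@H](O)c1ccc(OS(=O)(=O)C(F)(F)F)cc1)C(=C)c1cc(OCc2ccccc2)cc(OCc2ccccc2)c1
F5 | step 6 | (1R,2S,3E)-4-[4-(benzyloxy)phenyl]-2,3-bis[3,5-bis(benzyloxy)phenyl]-1-{4-[(trifluoromethylsulfonyl)oxy]phenyl}but-3-en-1-ol | c1ccccc1COc1cc(OCc2ccccc2)cc(c1)[C@H]([C@@H](O)c1ccc(OS(=O)(=O)C(F)(F)F)cc1)/C(=C\c1ccc(OCc2ccccc2)cc1)c1cc(OCc2ccccc2)cc(OCc2ccccc2)c1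
F6 | step 7 | tert-butyldimethylsilyl ether of 18 | c1ccccc1COc1cc(OCc2ccccc2)cc(c1)[C@H]([C@@H](O[Si](C)(C)C(C)(C)C)c1ccc(OS(=O)(=O)C(F)(F)F)cc1)/C(=C/c1ccc(OCc2ccccc2)cc1)c1cc(OCc2ccccc2)cc(OCc2ccccc2)c1
F7 | step 7 | tert-butyldimethylsilyl ether of 19 | c1ccccc1COc1ccc([C@@H]2c3c(OCc4ccccc4)cc(OCc4ccccc4)cc3[C@H]([C@@H](O[Si](C)(C)C(C)(C)C)c3ccc(OS(=O)(=O)C(F)(F)F)cc3)[C@H]2c2cc(OCc3ccccc3)cc(OCc3ccccc3)c2)cc1
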